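**Retrosynthetic overview**
1. The oxirane is the only ring made in the synthesis and is closed last, by C2–OH-directed epoxidation of the C3=C4 alkene; the C2–OH comes from Luche reduction of the carvone enone.
2. The C8 angelate and the C10 carbinol come from one anti-selective Evans–Tishchenko hydride/acyl transfer from (Z)-2-methylbut-2-enal onto an 8-hydroxy-10-ketone (the proposed new step).
3. The C8–C9 bond and the C8 stereocentre come from a diisopinocampheylboron aldol of a C9–C13 methyl ketone with a C8 enal.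
4. The enal comes from the isopropenyl group by allylic chlorination and N-oxide oxidation; the cis C1 angelate comes from SN2 inversion of trans-6-hydroxycarvone triflate by cesium angelate.
5. The cyclohexene ring and C6 are taken intact from (S)-carvone; no carbocycle is built.

Assumption: bisabolane numbering is used for locants (ring C1–C6 with the ring angelate on C1 and the side chain on C6; chain C7–C11 with exocyclic methylene C14), and (S)-carvone, angelic acid, methyl angelate and 3-hydroxy-3-methylbutan-2-one are taken as commercial.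

**Route**

Step 1
Reactants: 1 (S)-(+)-carvone
Product: 3 trans-6-hydroxycarvone, via potassium dienolate 2 (not isolated)
Conditions: KN(SiMe3)2, THF, −78 °C; then Davis oxaziridine, −78 °C; AcOH quench
Reagents that add atoms: KN(SiMe3)2 C[Si](C)(C)N([K])[Si](C)(C)C (potassium of intermediate 2); 3-phenyl-2-(phenylsulfonyl)oxaziridine O=S(=O)(c1ccccc1)N1OC1c1ccccc1 (the new oxygen)
Why: Kinetic deprotonation gives the cross-conjugated enolate, which the oxaziridine hydroxylates (Davis enolate oxidation) on the face anti to the adjacent isopropenyl group, so the new C1–O bond is trans to the side chain as required for the inversion in step 2.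

Step 2
Reactants: 3 trans-6-hydroxycarvone
Product: 5 cis-6-angeloyloxycarvone, via trans triflate 4 (not isolated)
Conditions: Tf2O, 2,6-lutidine, CH2Cl2, −40 °C; then angelic acid (3 equiv), Cs2CO3 (3 equiv), 18-crown-6, MeCN, −20 °C to rt
Reagents that add atoms: triflic anhydride FC(F)(F)S(=O)(=O)OS(=O)(=O)C(F)(F)F (triflyl group of intermediate 4); angelic acid C/C=C(/C)C(=O)O (the angeloyloxy group)
Why: The α-keto triflate is a strong SN2 electrophile, so carboxylate displacement with inversion sets the 1S centre (ester cis to the C6 substituent) and never activates angelic acid as an acyl donor, which protects its Z geometry.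

Step 3
Reactants: 5 cis-6-angeloyloxycarvone
Product: 6 allylic chloride
Conditions: Ca(OCl)2, CO2 (dry ice), CH2Cl2/H2O, 0 °C
Reagents that add atoms: calcium hypochlorite [Ca+2].[O-]Cl.[O-]Cl
Why: Hypochlorous acid undergoes an ene-type allylic chlorination only with the electron-rich 1,1-disubstituted isopropenyl alkene (the enone and angelate alkenes are electron-poor), giving the 2-substituted allyl chloride with the exocyclic methylene kept and no stereocentre touched.

Step 4
Reactants: 6 allylic chloride
Product: 7 enal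
Conditions: NMO (4 equiv), KI (cat.), MeCN, 40 °C
Reagents that add atoms: N-methylmorpholine N-oxide C[N+]1([O-])CCOCC1
Why: SN2 attack of the N-oxide on the iodide-activated primary allylic halide and collapse of the alkoxyammonium salt (Ganem/Kornblum-type oxidation) gives the 2-substituted acrolein under nearly neutral conditions that spare the α-acyloxy ketone.

Step 5
Reactants: 8 3-hydroxy-3-methylbutan-2-one
Product: 9 3-methyl-3-(triethylsilyloxy)butan-2-one
Conditions: TESOTf, 2,6-lutidine, CH2Cl2, −78 to 0 °C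
Reagents that add atoms: triethylsilyl triflate CC[Si](CC)(CC)OS(=O)(=O)C(F)(F)F
Why: Silyl triflate silylation of the tertiary alcohol is fast at low temperature and masks the hydroxyl before boron enolisation.

Step 6
Reactants: 7 enal; 9 3-methyl-3-(triethylsilyloxy)butan-2-one
Product: 12 (8S)-β-hydroxy ketone, via boron enolate 10 (not isolated), via boron aldolate 11 (not isolated)
Conditions: 9 (1.6 equiv), (+)-Ipc2BCl (1.5 equiv), Et3N, Et2O, 0 °C; then 7, −78 to −20 °C; then H2O2, MeOH, pH 7 buffer, 0 °C
Reagents that add atoms: (+)-B-chlorodiisopinocampheylborane ClB([C@H]1C[C@H]2C[C@@H]([C@@H]1C)C2(C)C)[C@H]1C[C@H]2C[C@@H]([C@@H]1C)C2(C)C (boryl group of intermediates 10 and 11)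
Why: The methyl ketone can enolise on one side only, and its diisopinocampheylboron enolate adds to the aldehyde in a reagent-controlled asymmetric boron aldol reaction in which the (+)-Ipc ligands direct attack to the Si face of the enal, giving the 8S carbinol (expected dr about 5:1, minor epimer removed by chromatography).

Step 7
Reactants: 13 methyl angelate
Product: 14 (2Z)-2-methylbut-2-en-1-ol
Conditions: iBu2AlH (2.3 equiv), CH2Cl2, −78 to 0 °C; aqueous work-up
Reagents that add atoms: none
Why: 1,2-Reduction of the conjugated ester by the aluminium hydride (DIBAL reduction) leaves the trisubstituted Z alkene untouched.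

Step 8
Reactants: 14 (2Z)-2-methylbut-2-en-1-ol
Product: 15 (2Z)-2-methylbut-2-enal
Conditions: MnO2 (15 equiv), pentane/CH2Cl2, 0 °C, dark; filtered solution used at once
Reagents that add atoms: none
Why: Heterogeneous MnO2 oxidation of the allylic alcohol is neutral, which is the mildest way to keep the labile Z-enal from isomerising to tiglic aldehyde.

Step 9
Reactants: 12 (8S)-β-hydroxy ketone; 15 (2Z)-2-methylbut-2-enal
Product: 16 8-angelate 10-alcohol
Conditions: SmI2 (0.3 equiv) premixed with 15 (4 equiv) in THF at −20 °C until the blue colour is gone; then 12, −20 °C, dark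
Reagents that add atoms: none
Why: Proposed new method: an Evans–Tishchenko reduction in which the sacrificial aldehyde is the Z-enal 15, so that the hemiacetal formed at O8 on trivalent samarium delivers its carbinol hydride intramolecularly through a chair-like six-membered transition state to the C10 ketone (anti, giving 10S) and is itself oxidised to the C8 angelate, which sets C10 and installs the hindered ester in one step; the closest known reaction is the samarium-catalysed Evans–Tishchenko reduction of β-hydroxy ketones with saturated or aromatic aldehydes, and the new elements are a configurationally labile Z-enal as hydride donor and a catalyst premixed with the aldehyde so that no divalent samarium meets the α-acyloxy ketone.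

Step 10
Reactants: 16 8-angelate 10-alcohol
Product: 17 enone diol
Conditions: HF·pyridine, pyridine, THF, 0 °C
Reagents that add atoms: none
Why: Buffered fluoride desilylation cleaves the tertiary triethylsilyl ether without acyl migration or damage to the enone and angelates.

Step 11
Reactants: 17 enone diol
Product: 18 allylic triol
Conditions: NaBH4, CeCl3·7H2O, MeOH, −78 °C; AcOH quench at −78 °C
Reagents that add atoms: none
Why: In this Luche 1,2-reduction hydride adds axially to C2 anti to the axial C1 angelate (Felkin–Anh control and the usual carvone-to-cis-carveol preference agree), giving the equatorial 2-OH cis to both the C1 ester and the C6 side chain, while the esters are inert at −78 °C.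

Step 12
Reactants: 18 allylic triol
Product: 19 CNP0189369.2
Conditions: VO(acac)2 (10 mol %), t-BuOOH (1.5 equiv), CH2Cl2, 0 °C to rt
Reagents that add atoms: tert-butyl hydroperoxide CC(C)(C)OO
Why: In this hydroxyl-directed vanadium-catalysed epoxidation the C2 alkoxide-bound metal peroxide delivers oxygen to the C3=C4 alkene on the face of the C2–OH, giving the cis epoxy alcohol (3S,4R), while the angelate alkenes and the ester-deactivated 1,1-disubstituted alkene do not react.

**Compound list**
1 | (S)-(+)-carvone, (5S)-2-methyl-5-(prop-1-en-2-yl)cyclohex-2-en-1-one | C=C(C)[C@H]1CC=C(C)C(=O)C1 | starting material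
2 | cross-conjugated potassium dienolate of 1 (O–K on the former carbonyl carbon) | C=C(C)[C@H]1CC=C(C)C(O[K])=C1 | intermediate (not isolated)
3 | trans-6-hydroxycarvone, (5R,6R)-6-hydroxy-2-methyl-5-(prop-1-en-2-yl)cyclohex-2-en-1-one | C=C(C)[C@H]1CC=C(C)C(=O)[C@@H]1O | intermediate
4 | (1R,6R)-3-methyl-2-oxo-6-(prop-1-en-2-yl)cyclohex-3-en-1-yl trifluoromethanesulfonate (triflate trans to isopropenyl) | C=C(C)[C@H]1CC=C(C)C(=O)[C@@H]1OS(=O)(=O)C(F)(F)F | intermediate (not isolated)
5 | (1S,6R)-3-methyl-2-oxo-6-(prop-1-en-2-yl)cyclohex-3-en-1-yl (2Z)-2-methylbut-2-enoate (angelate cis to isopropenyl) | C=C(C)[C@H]1CC=C(C)C(=O)[C@H]1OC(=O)/C(C)=C\C | intermediate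
6 | (1S,6R)-6-(3-chloroprop-1-en-2-yl)-3-methyl-2-oxocyclohex-3-en-1-yl (2Z)-2-methylbut-2-enoate | C=C(CCl)[C@H]1CC=C(C)C(=O)[C@H]1OC(=O)/C(C)=C\C | intermediate
7 | (1S,6R)-3-methyl-2-oxo-6-(3-oxoprop-1-en-2-yl)cyclohex-3-en-1-yl (2Z)-2-methylbut-2-enoate | C=C(C=O)[C@H]1CC=C(C)C(=O)[C@H]1OC(=O)/C(C)=C\C | intermediate
8 | 3-hydroxy-3-methylbutan-2-one | CC(=O)C(C)(C)O | starting material
9 | 3-methyl-3-(triethylsilyloxy)butan-2-one | CC(=O)C(C)(C)O[Si](CC)(CC)CC | intermediate
10 | bis[(+)-isopinocampheyl]boron enolate of 9, {[3-methyl-3-(triethylsilyloxy)but-1-en-2-yl]oxy}bis(isopinocampheyl)borane | C=C(OB([C@H]1C[C@H]2C[C@@H]([C@@H]1C)C2(C)C)[C@H]1C[C@H]2C[C@@H]([C@@H]1C)C2(C)C)C(C)(C)O[Si](CC)(CC)CC | intermediate (not isolated)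
11 | O8-bis[(+)-isopinocampheyl]boryl aldolate of 12 (8S) | C=C([C@H](CC(=O)C(C)(C)O[Si](CC)(CC)CC)OB([C@H]2C[C@H]3C[C@@H]([C@@H]2C)C3(C)C)[C@H]2C[C@H]3C[C@@H]([C@@H]2C)C3(C)C)[C@H]1CC=C(C)C(=O)[C@H]1OC(=O)/C(C)=C\C | intermediate (not isolated)
12 | (1S,6R,8S)-1-angeloyloxy-8-hydroxy-11-(triethylsilyloxy)bisabola-3,7(14)-diene-2,10-dione | C=C([C@H](CC(=O)C(C)(C)O[Si](CC)(CC)CC)O)[C@H]1CC=C(C)C(=O)[C@H]1OC(=O)/C(C)=C\C | intermediate
13 | methyl angelate, methyl (2Z)-2-methylbut-2-enoate | C/C=C(/C)C(=O)OC | starting material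
14 | (2Z)-2-methylbut-2-en-1-ol | C/C=C(/C)CO | intermediate
15 | (2Z)-2-methylbut-2-enal | C/C=C(/C)C=O | intermediate
16 | (1S,6R,8S,10S)-1,8-bis(angeloyloxy)-10-hydroxy-11-(triethylsilyloxy)bisabola-3,7(14)-dien-2-one (8-O and 10-O anti) | C=C([C@H](C[C@H](O)C(C)(C)O[Si](CC)(CC)CC)OC(=O)/C(C)=C\C)[C@H]1CC=C(C)C(=O)[C@H]1OC(=O)/C(C)=C\C | intermediate
17 | (1S,6R,8S,10S)-1,8-bis(angeloyloxy)-10,11-dihydroxybisabola-3,7(14)-dien-2-one | C=C([C@H](C[C@H](O)C(C)(C)O)OC(=O)/C(C)=C\C)[C@H]1CC=C(C)C(=O)[C@H]1OC(=O)/C(C)=C\C | intermediate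
18 | (1S,2R,6R,8S,10S)-1,8-bis(angeloyloxy)bisabola-3,7(14)-diene-2,10,11-triol (2-OH, 1-OAng and C6 chain all cis) | C=C([C@H](C[C@H](O)C(C)(C)O)OC(=O)/C(C)=C\C)[C@H]1CC=C(C)[C@@H](O)[C@H]1OC(=O)/C(C)=C\C | intermediate
19 | CNP0189369.2, (1S,2S,3S,4R,6R,8S,10S)-1,8-bis(angeloyloxy)-3,4-epoxybisabol-7(14)-ene-2,10,11-triol (epoxide, 2-OH, 1-OAng and C6 chain all cis) | C=C([C@H](C[C@H](O)C(C)(C)O)OC(=O)/C(C)=C\C)[C@H]1C[C@H]2O[C@@]2(C)[C@@H](O)[C@H]1OC(=O)/C(C)=C\C | target

**Step count and risks**
Total step count: 12. Longest linear sequence: 9 steps from (S)-carvone (steps 1, 2, 3, 4, 6, 9, 10, 11, 12).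

The three steps most likely to fail:

Step 2 (SN2 of the α-keto triflate). The centre is secondary and flanked by the C6 substituent, so elimination with aromatisation to a phenol or enolisation may compete. The fallback sets out from 3 and comes back at 5. Mitsunobu inversion of 3 with 4-nitrobenzoic acid (PPh3, DIAD, toluene, 0 °C) gives the cis 4-nitrobenzoate F1. Brief methanolysis (K2CO3, MeOH, 0 °C) gives cis-6-hydroxycarvone F2. Esterification with retention, using the mixed anhydride of angelic acid and 2,4,6-trichlorobenzoyl chloride (Et3N, then toluene, 80 °C), gives 5.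

Step 4 (chloride to 2-substituted acrolein). The N-oxide displacement may be slow, and the basic medium could epimerise C1 or pull the enal into conjugation with loss of the C6 centre. The fallback sets out from 5 and comes back at 7, bypassing 6. Allylic hydroxylation of the isopropenyl methyl with SeO2 (0.5 equiv) and t-BuOOH in CH2Cl2 gives the allylic alcohol F3, and MnO2 in CH2Cl2 oxidises it to 7.

Step 9 (the proposed Evans–Tishchenko angeloyl transfer). Enal 15 may isomerise to the E isomer and deliver a tiglate, the hemiacetal of a hindered enal may form poorly, or retro-aldol may intervene. The fallback uses known chemistry, sets out from 12 and comes back at 17. Hydroxyl-directed anti reduction with Me4NBH(OAc)3 (MeCN/AcOH, −30 °C) gives the anti-8,10-diol F4. HF·pyridine gives the triol F5. 2,2-Dimethoxypropane with pyridinium p-toluenesulfonate gives the 10,11-acetonide F6, which leaves only the 8-OH free. Angeloylation with the angelic/2,4,6-trichlorobenzoic mixed anhydride (Et3N, toluene, 80 °C) gives the 8-angelate acetonide F7, and 80 % aqueous AcOH at rt removes the acetonide to give 17.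

**Further compounds**
F1 | step 2 | (1S,6R)-3-methyl-2-oxo-6-(prop-1-en-2-yl)cyclohex-3-en-1-yl 4-nitrobenzoate | C=C(C)[C@H]1CC=C(C)C(=O)[C@H]1OC(=O)c1ccc(cc1)[N+](=O)[O-]
F2 | step 2 | cis-6-hydroxycarvone, (5R,6S)-6-hydroxy-2-methyl-5-(prop-1-en-2-yl)cyclohex-2-en-1-one | C=C(C)[C@H]1CC=C(C)C(=O)[C@H]1O
F3 | step 4 | (1S,6R)-6-(3-hydroxyprop-1-en-2-yl)-3-methyl-2-oxocyclohex-3-en-1-yl (2Z)-2-methylbut-2-enoate | C=C(CO)[C@H]1CC=C(C)C(=O)[C@H]1OC(=O)/C(C)=C\C
F4 | step 9 | (1S,6R,8S,10S)-1-angeloyloxy-8,10-dihydroxy-11-(triethylsilyloxy)bisabola-3,7(14)-dien-2-one | C=C([C@H](C[C@H](O)C(C)(C)O[Si](CC)(CC)CC)O)[C@H]1CC=C(C)C(=O)[C@H]1OC(=O)/C(C)=C\C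
F5 | step 9 | (1S,6R,8S,10S)-1-angeloyloxy-8,10,11-trihydroxybisabola-3,7(14)-dien-2-one | C=C([C@H](C[C@H](O)C(C)(C)O)O)[C@H]1CC=C(C)C(=O)[C@H]1OC(=O)/C(C)=C\C
F6 | step 9 | (1S,6R,8S,10S)-1-angeloyloxy-8-hydroxy-10,11-(isopropylidenedioxy)bisabola-3,7(14)-dien-2-one | C=C([C@H](C[C@H](OC(C)(C)O2)C2(C)C)O)[C@H]1CC=C(C)C(=O)[C@H]1OC(=O)/C(C)=C\C
F7 | step 9 | (1S,6R,8S,10S)-1,8-bis(angeloyloxy)-10,11-(isopropylidenedioxy)bisabola-3,7(14)-dien-2-one | C=C([C@H](C[C@H](OC(C)(C)O2)C2(C)C)OC(=O)/C(C)=C\C)[C@H]1CC=C(C)C(=O)[C@H]1OC(=O)/C(C)=C\C
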